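## Strategy

1. Last cut: the two aryl benzyl ethers (4'-O and the phenol oxygen of the C6 benzyl group), which leads back to the protected flavanone 17.
2. Central cut: ring A is opened at C8–C8a and C5–C4a. This works because ring A carries O1, 5-OH and 7-OMe in a 1,3,5 pattern with the 2-hydroxybenzyl group on C6 between O5 and O7, which is a 2-benzyl-1,1,3-trioxygenated butadiene (C5 to C8, diene 14) joined to the C4a–C8a edge of a 2-aryl-2,3-dihydro-4H-pyran-4-one (7) that already contains C2.
3. Sulfinyl dihydropyranone 7 comes from dihydropyranone 4 by C5–S bond formation. Compound 4 is cut at C2–C3 and O1–C6 into aldehyde 1 and diene 2 (hetero-Diels–Alder).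
4. Diene 14 comes from methyl acetoacetate 10 and benzyl bromide 9 (bond from the α-carbon to the benzylic CH2), then enol ether and silyl ketene acetal formation.
5. Forward order of rings: ring C with ring B attached first, ring A annulated last and bringing the fourth arene with it. The final step only frees two phenols.
6. Stereochemistry: C2 (R), the only stereocenter, is set by the chiral BINOL/Ti(OiPr)4 catalyst in step 1 and is afterwards exposed only to neutral, mildly acidic or briefly amine-buffered steps.

Key step: step 8

Assumption: (R)-BINOL is taken to give the 2R dihydropyranone, by analogy with the usual facial preference of BINOL/titanium catalysts with aryl aldehydes; if the sense proves opposite, (S)-BINOL is used and nothing else changes.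

## Route

Step 1
Reactants: 1 4-(benzyloxy)benzaldehyde; 2 trans-1-methoxy-3-(trimethylsilyloxy)buta-1,3-diene (Danishefsky diene)
Product: 4 (R)-2-[4-(benzyloxy)phenyl]-2,3-dihydro-4H-pyran-4-one, via silyl aldol adduct 3 (not isolated)
Conditions: (R)-BINOL (20 mol%), Ti(OiPr)4 (10 mol%), 4 Å MS, Et2O, −20 °C; then CF3CO2H, CH2Cl2, 0 °C; aq. NaHCO3
Reagents that add atoms: none
Why: This is a catalytic enantioselective hetero-Diels–Alder reaction, which with this catalyst runs as a Mukaiyama aldol addition to the aldehyde bound to tetravalent titanium followed by acid-induced ring closure with loss of methanol, is established for 4-alkoxybenzaldehydes, and sets C2 because the chiral BINOL complex shields one face of the coordinated aldehyde.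

Step 2
Reactants: 4 (R)-2-[4-(benzyloxy)phenyl]-2,3-dihydro-4H-pyran-4-one
Product: 6 (R)-2-[4-(benzyloxy)phenyl]-5-(phenylthio)-2,3-dihydro-4H-pyran-4-one, via chloro sulfide adduct 5 (not isolated)
Conditions: PhSH, N-chlorosuccinimide, CH2Cl2, 0 °C (gives PhSCl); add 4, −78 °C to 0 °C; then Et3N, 0 °C
Reagents that add atoms: thiophenol, Sc1ccccc1 (used as benzenesulfenyl chloride, ClSc1ccccc1, made from it in the flask with N-chlorosuccinimide)
Why: This is an electrophilic sulfenylation of an enol ether, in which the sulfenyl chloride attacks C5 (the nucleophilic α-carbon of the vinylogous ester), chloride caps the oxocarbenium ion at C6, and triethylamine then removes HCl by E1cB elimination to restore the conjugated system without touching C2.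

Step 3
Reactants: 6 (R)-2-[4-(benzyloxy)phenyl]-5-(phenylthio)-2,3-dihydro-4H-pyran-4-one
Product: 7 (2R)-2-[4-(benzyloxy)phenyl]-5-(phenylsulfinyl)-2,3-dihydro-4H-pyran-4-one (both configurations at sulfur)
Conditions: mCPBA (1.0 equiv), CH2Cl2, −78 °C to −20 °C; aq. NaHCO3/Na2S2O3
Reagents that add atoms: mCPBA, O=C(OO)c1cccc(Cl)c1
Why: One equivalent of peracid at low temperature oxidizes the sulfide chemoselectively to the sulfoxide while the electron-poor enol ether alkene stays inert, and the mixture at the new sulfur stereocenter is irrelevant because sulfur is expelled in step 8.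

Step 4
Reactants: 8 2-(benzyloxy)benzyl alcohol
Product: 9 2-(benzyloxy)benzyl bromide
Conditions: PBr3 (0.4 equiv), Et2O, 0 °C
Reagents that add atoms: phosphorus tribromide, BrP(Br)Br
Why: Bromination of a primary benzylic alcohol with PBr3 proceeds by SN2 displacement of the phosphite ester and leaves the aryl benzyl ether untouched.

Step 5
Reactants: 10 methyl acetoacetate; 9 2-(benzyloxy)benzyl bromide
Product: 11 methyl 2-[2-(benzyloxy)benzyl]-3-oxobutanoate (racemic)
Conditions: 10 (1.5 equiv), NaH (1.4 equiv), THF, 0 °C; then 9 (1.0 equiv), 0 °C to rt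
Reagents that add atoms: none
Why: This is the acetoacetic ester alkylation, in which the sodium enolate is C-benzylated by the reactive benzylic bromide, the excess of 10 suppresses double alkylation, and the racemic α-center disappears in step 6.

Step 6
Reactants: 11 methyl 2-[2-(benzyloxy)benzyl]-3-oxobutanoate
Product: 13 methyl 2-[2-(benzyloxy)benzyl]-3-methoxybut-2-enoate (E/Z mixture accepted), via dimethyl ketal 12 (not isolated)
Conditions: HC(OMe)3 (3 equiv), H2SO4 (cat.), MeOH, rt; then TsOH (cat.), PhMe, reflux with removal of MeOH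
Reagents that add atoms: trimethyl orthoformate, COC(OC)OC
Why: Acid-catalysed ketalization with the orthoformate followed by loss of methanol is the standard route to β-methoxy enoates, and either alkene isomer (or any deconjugated enol ether) converges on the same dienolate in step 7.

Step 7
Reactants: 13 methyl 2-[2-(benzyloxy)benzyl]-3-methoxybut-2-enoate
Product: 14 2-[2-(benzyloxy)benzyl]-1,3-dimethoxy-1-(trimethylsilyloxy)buta-1,3-diene
Conditions: LiN(iPr)2 (LDA, 1.1 equiv), THF, −78 °C; Me3SiCl, −78 °C to rt; non-aqueous work-up (hexane, filtration), used crude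
Reagents that add atoms: chlorotrimethylsilane, C[Si](C)(C)Cl
Why: Vinylogous (γ) deprotonation of the β-methoxy enoate and O-silylation of the extended enolate is the standard preparation of Brassard-type vinylketene acetals and tolerates a carbon substituent at C2.

Step 8
Reactants: 7 (2R)-2-[4-(benzyloxy)phenyl]-5-(phenylsulfinyl)-2,3-dihydro-4H-pyran-4-one; 14 2-[2-(benzyloxy)benzyl]-1,3-dimethoxy-1-(trimethylsilyloxy)buta-1,3-diene
Product: 17 (2R)-4'-O-benzyl-6-[2-(benzyloxy)benzyl]-5-hydroxy-7-methoxyflavanone, via cycloadduct 15 (not isolated), via sulfinyl diketone 16 (not isolated)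
Conditions: 14 (2.5 equiv), ZnCl2 (0.2 equiv, Et2O solution), CH2Cl2, −20 °C to rt; then PhMe, 60 °C
Reagents that add atoms: none
Why: Proposed new method: the CH2 terminus of 14 should attack C6 of 7 (β to both ketone and sulfinyl group) and the acetal carbon should then bond to the sulfinyl-bearing C5, either as an asynchronous [4+2] cycloaddition or as a Mukaiyama–Michael addition followed by 6-exo-trig Claisen-type closure, so that C8–C8a and C5–C4a (flavanone numbering) form and ring A closes as a six-membered carbocycle on the C4a–C8a edge of ring C. The closest known reaction type is the Brassard-diene benzannulation of halo- or sulfinylquinones and of 3-acceptor-substituted chromones with eliminative aromatization, together with Lewis acid promoted Mukaiyama–Michael additions of silyl ketene acetals to 2,3-dihydro-4H-pyran-4-ones, but a 5-sulfinyl dihydropyranone has not been used as the two-carbon partner. Adduct 15 should lose methoxytrimethylsilane to reveal the C5 ketone in 16, whose sulfinyl group lies cis to C8a–H after suprafacial addition and leaves as benzenesulfenic acid by thermal syn-elimination, after which enolization of the dienone gives the hydrogen-bonded 5-OH phenol. No lasting stereocenter is formed, since C4a, C8a, the acetal carbon and sulfur all lose their stereochemistry on aromatization, so facial selectivity is immaterial and C2 (R) is a bystander under these neutral to weakly Lewis acidic conditions. The step needs head-to-tail regioselectivity, which the matched polarization of 14 (nucleophilic C4) and of 7 (electrophilic C6, reinforced by ZnCl2 chelated between sulfinyl and ketone oxygens) should secure, placing the benzyl group on C6 between 5-OH and 7-OMe and leaving O1 on C8a. It also needs aromatization by loss of sulfur and not of O1, which is secured because C4a carries the sulfinyl group and no hydrogen.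

Step 9
Reactants: 17 (2R)-4'-O-benzyl-6-[2-(benzyloxy)benzyl]-5-hydroxy-7-methoxyflavanone
Product: 18 (+)-methylphelligrin A, (2R)-5-hydroxy-6-(2-hydroxybenzyl)-2-(4-hydroxyphenyl)-7-methoxychroman-4-one
Conditions: H2 (1 atm), 10% Pd/C, EtOAc, rt, stopped at full debenzylation
Reagents that add atoms: none
Why: Hydrogenolysis of aryl benzyl ethers over Pd/C in a neutral aprotic solvent is faster than cleavage of the cyclic C2–O1 benzylic ether and avoids the base-induced ring opening to the chalcone that would racemize C2, so the stereocenter should be retained.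

## Compound list

1 | 4-(benzyloxy)benzaldehyde | O=Cc1ccc(OCc2ccccc2)cc1 | starting material
2 | trans-1-methoxy-3-(trimethylsilyloxy)buta-1,3-diene (Danishefsky diene) | CO/C=C/C(=C)O[Si](C)(C)C | starting material
3 | (R,E)-5-[4-(benzyloxy)phenyl]-1-methoxy-5-(trimethylsilyloxy)pent-1-en-3-one (silyl aldol adduct) | CO/C=C/C(=O)C[C@@H](O[Si](C)(C)C)c1ccc(OCc2ccccc2)cc1 | intermediate
4 | (R)-2-[4-(benzyloxy)phenyl]-2,3-dihydro-4H-pyran-4-one | O=C1C[C@H](c2ccc(OCc3ccccc3)cc2)OC=C1 | intermediate
5 | (2R)-2-[4-(benzyloxy)phenyl]-6-chloro-5-(phenylthio)tetrahydro-4H-pyran-4-one (mixture at C5 and C6) | O=C1C[C@H](c2ccc(OCc3ccccc3)cc2)OC(Cl)C1Sc1ccccc1 | intermediate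
6 | (R)-2-[4-(benzyloxy)phenyl]-5-(phenylthio)-2,3-dihydro-4H-pyran-4-one | O=C1C[C@H](c2ccc(OCc3ccccc3)cc2)OC=C1Sc1ccccc1 | intermediate
7 | (2R)-2-[4-(benzyloxy)phenyl]-5-(phenylsulfinyl)-2,3-dihydro-4H-pyran-4-one (mixture at sulfur) | O=C1C[C@H](c2ccc(OCc3ccccc3)cc2)OC=C1S(=O)c1ccccc1 | intermediate
8 | 2-(benzyloxy)benzyl alcohol | OCc1ccccc1OCc1ccccc1 | starting material
9 | 2-(benzyloxy)benzyl bromide | BrCc1ccccc1OCc1ccccc1 | intermediate
10 | methyl acetoacetate | COC(=O)CC(C)=O | starting material
11 | methyl 2-[2-(benzyloxy)benzyl]-3-oxobutanoate (racemic) | COC(=O)C(Cc1ccccc1OCc1ccccc1)C(C)=O | intermediate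
12 | methyl 2-[2-(benzyloxy)benzyl]-3,3-dimethoxybutanoate (dimethyl ketal, racemic) | COC(=O)C(Cc1ccccc1OCc1ccccc1)C(C)(OC)OC | intermediate
13 | methyl 2-[2-(benzyloxy)benzyl]-3-methoxybut-2-enoate (E/Z mixture) | COC(=O)C(Cc1ccccc1OCc1ccccc1)=C(C)OC | intermediate
14 | 2-[2-(benzyloxy)benzyl]-1,3-dimethoxy-1-(trimethylsilyloxy)buta-1,3-diene | C=C(OC)C(Cc1ccccc1OCc1ccccc1)=C(OC)O[Si](C)(C)C | intermediate
15 | (2R)-2-[4-(benzyloxy)phenyl]-6-[2-(benzyloxy)benzyl]-5,7-dimethoxy-4a-(phenylsulfinyl)-5-(trimethylsilyloxy)-2,3,4a,5,8,8a-hexahydro-4H-chromen-4-one (cis-fused cycloadduct, mixture at C4a, C5, C8a and sulfur) | COC1=C(Cc2ccccc2OCc2ccccc2)C(OC)(O[Si](C)(C)C)C2(S(=O)c3ccccc3)C(=O)C[C@H](c3ccc(OCc4ccccc4)cc3)OC2C1 | intermediate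
16 | (2R)-2-[4-(benzyloxy)phenyl]-6-[2-(benzyloxy)benzyl]-7-methoxy-4a-(phenylsulfinyl)-2,3,8,8a-tetrahydro-4H-chromene-4,5(4aH)-dione (sulfinyl diketone, mixture at C4a, C8a and sulfur) | COC1=C(Cc2ccccc2OCc2ccccc2)C(=O)C2(S(=O)c3ccccc3)C(=O)C[C@H](c3ccc(OCc4ccccc4)cc3)OC2C1 | intermediate
17 | (2R)-4'-O-benzyl-6-[2-(benzyloxy)benzyl]-5-hydroxy-7-methoxyflavanone | COc1cc2c(c(O)c1Cc1ccccc1OCc1ccccc1)C(=O)C[C@H](c1ccc(OCc3ccccc3)cc1)O2 | intermediate
18 | (+)-methylphelligrin A, (2R)-5-hydroxy-6-(2-hydroxybenzyl)-2-(4-hydroxyphenyl)-7-methoxychroman-4-one | COc1cc2c(c(O)c1Cc1ccccc1O)C(=O)C[C@H](c1ccc(O)cc1)O2 | target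

## Step count and risks

Total: 9 steps. Longest linear sequence: 6 steps (8 → 9 → 11 → 13 → 14 → 17 → 18). The other arm, 1 → 4 → 6 → 7, joins at step 8.

**Step 8 (labelled new method).** Three things may go wrong:
- ring A may fail to close because the sulfinyl group is lost right after the first C–C bond forms;
- the acid-labile diene may be hydrolysed by the Lewis acid before it adds;
- Lewis acid ionization of the C2–O1 bond may erode the enantiomeric purity.

The fallback uses known chemistry only: ring A is taken from an aromatic precursor and C2 is set by catalytic asymmetric conjugate addition. It sets out from bromide 9 and rejoins the route at 17. Commercial 2',6'-dihydroxy-4'-methoxyacetophenone is condensed with N,N-dimethylformamide dimethyl acetal to (E)-3-(dimethylamino)-1-(2,6-dihydroxy-4-methoxyphenyl)prop-2-en-1-one F1. Acid treatment cyclizes it to 5-hydroxy-7-methoxychromone F2; the two hydroxyls are equivalent, so no regiochemical question arises. Iodination ortho to the hydrogen-bonded 5-OH with benzyltrimethylammonium dichloroiodate/CaCO3, as known for 5-hydroxy-7-alkoxyflavones, gives 5-hydroxy-6-iodo-7-methoxychromone F3. Bromide 9 is converted with zinc dust/LiCl in THF into 2-(benzyloxy)benzylzinc bromide F4. Negishi coupling of F3 with F4 (Pd(OAc)2/SPhos, slow addition of the zinc reagent) gives 6-[2-(benzyloxy)benzyl]-5-hydroxy-7-methoxychromone F5. Base-free asymmetric conjugate addition of 4-(benzyloxy)phenylboronic acid to F5, with Pd(OCOCF3)2 (divalent palladium), the t-BuPyOx antipode that gives the 2R product, NH4PF6 and water in ClCH2CH2Cl at 60 °C, then delivers 17.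

**Step 2.** The sulfenyl chloride may add without clean re-elimination, or the oxocarbenium ion and HCl formed on the way may open ring C at C2–O1 and erode the enantiomeric purity. The fallback replaces electrophilic sulfur by iodination followed by metal-catalysed C–S bond formation. It sets out from 4 and rejoins at 6. Compound 4 is α-iodinated with I2/pyridine in CH2Cl2 to (R)-2-[4-(benzyloxy)phenyl]-5-iodo-2,3-dihydro-4H-pyran-4-one F6. The vinyl iodide is then coupled with thiophenol (Pd2(dba)3/Xantphos, iPr2NEt, dioxane, 80 °C) to give 6.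

**Step 7.** Deprotonation of the γ-methyl group of a tetrasubstituted enol ether may be slow, especially in the isomer with the methyl group trans to the ester, so that amide addition or benzylic deprotonation competes. The fallback moves the proton to be removed to a doubly activated position. It sets out from 9 and rejoins at 14. Commercial methyl (E)-3-methoxybut-2-enoate is deprotonated with LiN(iPr)2 in THF at −78 °C and the dienolate is alkylated with 9 at its α-carbon, as ester dienolates generally are, to give methyl 2-[2-(benzyloxy)benzyl]-3-methoxybut-3-enoate F7. Its α-hydrogen is both allylic and α to the ester, so a second deprotonation with LiN(iPr)2 and silylation with Me3SiCl leads to 14.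

## Further compounds

F1 | step 8 | (E)-3-(dimethylamino)-1-(2,6-dihydroxy-4-methoxyphenyl)prop-2-en-1-one | CN(C)/C=C/C(=O)c1c(O)cc(OC)cc1O
F2 | step 8 | 5-hydroxy-7-methoxy-4H-chromen-4-one | COc1cc(O)c2c(=O)ccoc2c1
F3 | step 8 | 5-hydroxy-6-iodo-7-methoxy-4H-chromen-4-one | COc1cc2occc(=O)c2c(O)c1I
F4 | step 8 | 2-(benzyloxy)benzylzinc bromide | Br[Zn]Cc1ccccc1OCc1ccccc1
F5 | step 8 | 6-[2-(benzyloxy)benzyl]-5-hydroxy-7-methoxy-4H-chromen-4-one | COc1cc2occc(=O)c2c(O)c1Cc1ccccc1OCc1ccccc1
F6 | step 2 | (R)-2-[4-(benzyloxy)phenyl]-5-iodo-2,3-dihydro-4H-pyran-4-one | O=C1C[C@H](c2ccc(OCc3ccccc3)cc2)OC=C1I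
F7 | step 7 | methyl 2-[2-(benzyloxy)benzyl]-3-methoxybut-3-enoate | C=C(OC)C(Cc1ccccc1OCc1ccccc1)C(=O)OC
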